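## Structural features

The target is a spiro[5.5]undecane of the chamigrane type, numbered here so that ring B is C1–C5, the spiro carbon is C6 and ring A is C6–C11. Ring A carries a gem-dimethyl group at C7, a secondary bromide at C8 and an exocyclic methylidene at C11; ring B carries a secondary bromide at C2 next to a tertiary methyl carbinol at C3. The rings meet only at the quaternary C6, which lies between the quaternary C7 and the sp2 C11 and is a stereocentre only because the C1 arm leads to the bromohydrin and the C5 arm does not. Of the four stereocentres, C2 and C3 are adjacent, C6 sits across ring B from them, and C8 is neopentylic and separated from C6 by C7. The fragile groups are the trans-bromohydrin (epoxide closure with base), the neopentylic C8 bromide (elimination, methyl migration) and the 1,1-disubstituted alkene, which faces a tertiary alcohol cis to C11 across ring B (acid would isomerise it or bridge it as an ether). The real difficulty is twofold: building the congested C6 in the right sense, and placing the C3 hydroxyl cis and the C2 bromide trans to C11, both equatorial in the chair that keeps C7 equatorial. That arrangement is the opposite of what trans-diaxial opening of a C2=C3 bromonium ion by an external nucleophile would give. The key step uses the fact that C11, at the carboxylic acid level on C6, stands 1,4 to C3 across ring B, so a C6 carboxylate can reach C3 through a boat and pass the configuration of C6 on to C3 and C2.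

## Logic of the disconnections

**26 to 25.** The C11=CH2 bond is cut back to a C11 carbonyl. The alkene is the most acid-sensitive group and is best made last, and a C11 ketone is what an acylative closure of ring A delivers. The forward step must be a non-basic methylenation that works next to the spiro carbon and leaves a bromohydrin and two secondary bromides alone.

**25 to 24 to 23.** The C8–Br bond is cut back to a C8–O bond of opposite configuration, free in 24 and silylated in 23. Oxygen at C8 is the handle that controls C6 earlier, and as a silyl ether it survives the organometallic step. The forward demand is an SN2 inversion at a neopentylic ring carbon, with the silyl group removed before any alkene is present.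

**23 to 20.** The C10–C11 bond of ring A is cut. The lactone carbonyl of 20 is already attached to C6 and serves as acyl acceptor for a C10 carbanion; opening the lactone in this way also frees the C3 hydroxyl. Ring A, the C11 carbonyl and the free carbinol therefore come from one step. The step needs halogen–metal exchange at the primary iodide to outrun any reaction at the secondary bromide, and a single addition to the carbonyl.

**20 to 19 to 18.** Only the C10 substituent changes (iodide, alcohol, silyl ether). The forward steps must tell the primary silyl ether from the neopentylic secondary one.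

**18 to 17.** The C3–O and C2–Br bonds are cut. They are trans to each other and the oxygen is cis to C11, which is the signature of an anti addition with the C6 carboxyl as internal nucleophile. Two stereocentres and one ring disappear, leaving only C6 and C8. The forward step needs Markovnikov closure at C3. The C8 oxygen must be masked in 17: with a free C8 hydroxyl the acid would be a γ-hydroxy acid carrying a gem-dimethyl group, which would close to 14 on acidification, and in 18 the hydroxyl could take over the acyl group from the C3 oxygen.

**17 to 14.** The C8 oxygen is reconnected to C11 as a γ-lactone. In the five-membered ring C8 and C6 are 1,3-related, so C8 can direct the construction of C6. The forward step must open the lactone and protect C8–O without ever acidifying a free hydroxy acid.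

**14 to 8 and 12.** The C6–C1 and C6–C5 bonds are cut, which removes ring B and the quaternary stereocentre in one convergent operation. The forward step requires the allylic terminus of 12 to react first and the ring-closing alkylation to occur anti to the C8 side chain.

**12 to 10 to 9.** The two C–Br bonds go back to C–O bonds and then to a lactone, so that the Z-alkene is taken from a ring and never has to be made selectively.

**8 to 6 to 4.** The lactone C–O bond comes from oxidation of a 1,4-diol, and the C11 oxygen from anti-Markovnikov hydration of a vinyl group. Both steps must leave C8 and the silyl ether alone.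

**4 to 1 and 2.** The C7–C8 bond is cut. One step brings in C7 with its two methyl groups, C6 and C11, and sets C8 by catalyst control. It must give the branched (tert-prenyl) regiochemistry with high enantioselectivity.

## Other disconnections considered

**Alternative 1:** The cut is the C6–C11 bond, with ring B drawn back to a phenol. A cationic gold catalyst such as Ph3PAuNTf2 would activate the terminal alkyne of phenol A1; the para carbon would attack the internal alkyne carbon in a 6-exo-dig ipso cyclisation to give spirodienone A2.
- In its favour: one catalytic step would close ring A, create the spiro carbon next to C7 and leave the methylidene in place, and the C8 bromide could be carried from the start. On ring A construction and on avoiding a hindered-ketone methylenation and a late displacement on ring A it is better than the chosen plan.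
- Against it: in A2 the two arms of ring B are alike, so C6 is not yet a stereocentre. C6, C3 and C2 would all have to be created by telling the C1=C2 arm from the C4=C5 arm under the influence of C8, which is insulated by C7.
- The C3 methyl would still have to be added and one arm reduced. The bromohydrin would have to come from intermolecular attack on a C2=C3 alkene, which opens trans-diaxially and would favour the wrong trans isomer, in the presence of a second alkene.
- Mechanistically the ipso attack on an unactivated alkyne competes with ortho hydroarylation.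
- Comparison: shorter than the chosen plan as far as A2, but longer and less controlled afterwards. The chosen plan spends more steps on ring A but sets C2 and C3 in one step from C6.

**Alternative 2:** The cuts are C1–C6 and a temporary C1–C11 bond. Diazoketone A3, with a tetrasubstituted C6=C11 alkene in a preformed ring A, would be decomposed with Cu(acac)2 or Rh2(OAc)4. The carbenoid would add across the alkene, closing ring B and giving cyclopropyl ketone A4. Heating would then trigger a retro-ene reaction (homo-1,5-hydrogen shift from the C11 methyl to the carbonyl oxygen) that breaks C1–C11 and gives methylidene ketone A5.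
- In its favour: the spiro carbon and the methylidene would come from one strategic sequence, and the cis relation of methyl and acyl that the retro-ene step needs is guaranteed by the ring fusion. No hindered ketone is methylenated and no organolithium is used; on these points it is better than the chosen plan.
- C6 would be set by the face of cyclopropanation relative to the C8 silyl ether, a relay across C7 of the same kind as in the spiroannulation of the chosen plan; here the two are equal.
- Against it: A5 has only a C2 ketone in ring B. The C3 methyl, the C3 hydroxyl and the C2 bromide would need several further steps, and the bromohydrin would again come from an intermolecular addition that favours the diaxial isomer.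
- Six-membered cyclopropanation of a tetrasubstituted alkene competes with C–H insertion, the retro-ene step needs high temperature, and C8 would still need inversion.
- Comparison: comparable step count up to A5, clearly longer after it.

**Alternative 3:** The cuts are C5–C6 and C1–C6, so that ring B arrives as one piece. The kinetic α′-enolate of enone A6 would be alkylated at C6 by the C5 iodide of diiodide A7 and, after a second deprotonation, by its C1 iodide, to give spiro enone A8.
- In its favour: it is convergent, and C2 and C3 would arrive oxygenated with their configuration set by reagent control in an asymmetric dihydroxylation. In absolute control of C3 it is the equal of the chosen plan, and in convergence it is arguably better.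
- Against it: the second alkylation must build the spiro carbon next to C7 with an unactivated primary iodide bearing a β-oxygen, where elimination and O-alkylation are likely. The chosen plan starts its spiroannulation with an allylic bromide on a lactone enolate, which is easier, but the face-selectivity problem at C6 is the same in both (equal).
- After A8 the cis-diol would have to become the trans-bromohydrin by inversion at C2, a second hindered SN2 next to a tertiary carbinol, in addition to the one at C8. The enone must also be reduced and C11 methylenated.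
- Comparison: similar step count to the spiro skeleton, but more steps and one more difficult displacement afterwards.

Key step: step 8

Assumption: the iridium catalyst built on (R)-SEGPHOS is taken to deliver the (3R) carbinol 4 in step 1; if the opposite sense is found, (S)-SEGPHOS is used and nothing else changes.

## Route

Step 1
Reactants: 1 3-[tert-butyl(dimethyl)silyl]oxypropan-1-ol; 2 3-methylbuta-1,2-diene
Product: 4 (3R)-1-[tert-butyl(dimethyl)silyl]oxy-4,4-dimethylhex-5-en-3-ol, via aldehyde 3 (not isolated)
Conditions: preformed iridium π-allyl C,O-benzoate complex [from [Ir(cod)Cl]2, (R)-SEGPHOS, 4-cyano-3-nitrobenzoic acid, allyl acetate, Cs2CO3] (5 mol %), 2 (2 equiv), toluene, 60 °C, sealed tube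
Reagents that add atoms: none
Why: Iridium-catalysed transfer-hydrogenative carbonyl tert-prenylation: the alcohol is dehydrogenated to aldehyde 3, the iridium hydride adds to the allene, and the resulting prenyl-iridium species adds through its dimethyl-substituted carbon in a closed chair transition state. The chiral bisphosphine selects the aldehyde face and so sets C8; the coupling is redox-neutral.

Step 2
Reactants: 4 (3R)-1-[tert-butyl(dimethyl)silyl]oxy-4,4-dimethylhex-5-en-3-ol
Product: 6 (4R)-6-[tert-butyl(dimethyl)silyl]oxy-3,3-dimethylhexane-1,4-diol, via alkylborane 5 (not isolated)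
Conditions: 9-BBN (2.2 equiv), THF, 0 °C to rt; then NaOH, H2O2, 0 °C
Reagents that add atoms: hydrogen peroxide, OO
Why: Anti-Markovnikov hydroboration–oxidation; the bulky borane places boron only on the terminal carbon of the neopentylic vinyl group, and C8 is not involved.

Step 3
Reactants: 6 (4R)-6-[tert-butyl(dimethyl)silyl]oxy-3,3-dimethylhexane-1,4-diol
Product: 8 (5R)-5-[2-[tert-butyl(dimethyl)silyl]oxyethyl]-4,4-dimethyloxolan-2-one, via lactol 7 (not isolated)
Conditions: TEMPO (10 mol %), PhI(OAc)2 (2.5 equiv), CH2Cl2, rt
Reagents that add atoms: none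
Why: Oxoammonium-mediated oxidative lactonisation of a 1,4-diol: only the primary alcohol is oxidised, the aldehyde is trapped by the C8 hydroxyl as lactol 7, and a second oxidation gives the γ-lactone. The silyl ether and C8 are untouched.

Step 4
Reactants: 9 4-methyl-5,6-dihydro-2H-pyran-2-one
Product: 10 (2Z)-3-methylpent-2-ene-1,5-diol
Conditions: iBu2AlH (4.2 equiv), CH2Cl2, −78 °C to 0 °C; aq. potassium sodium tartrate
Reagents that add atoms: none
Why: 1,2-Reduction of an α,β-unsaturated lactone to the allylic diol; the Z geometry is inherited from the ring because the double bond is never broken.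

Step 5
Reactants: 10 (2Z)-3-methylpent-2-ene-1,5-diol
Product: 12 (2Z)-1,5-dibromo-3-methylpent-2-ene, via bis-mesylate 11 (not isolated)
Conditions: MsCl (2.3 equiv), Et3N (2.6 equiv), THF, −40 °C; then LiBr (6 equiv), THF, 0 °C to rt; used at once
Reagents that add atoms: lithium bromide, [Li+].[Br-]
Why: Sulfonylation of both primary hydroxyls followed by SN2 exchange with bromide. Fast double activation at low temperature avoids cyclisation of a mono-activated Z-diol to a dihydropyran, and the neutral exchange keeps the Z-alkene.

Step 6
Reactants: 8 (5R)-5-[2-[tert-butyl(dimethyl)silyl]oxyethyl]-4,4-dimethyloxolan-2-one; 12 (2Z)-1,5-dibromo-3-methylpent-2-ene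
Product: 14 (3R,5S)-3-[2-[tert-butyl(dimethyl)silyl]oxyethyl]-4,4,8-trimethyl-2-oxaspiro[4.5]dec-7-en-1-one, via monoalkylated lactone 13 (not isolated)
Conditions: LiN(iPr)2 (1.05 equiv), THF, −78 °C; 12 (1.1 equiv), −78 to −30 °C; then KN(SiMe3)2 (1.3 equiv), THF/DMPU, −78 to 0 °C
Reagents that add atoms: none
Why: Double enolate alkylation (spiroannulation): the allylic bromide reacts first and forms C6–C1, then the second enolate closes ring B by 6-exo-tet displacement of the homoallylic bromide and forms C6–C5. C6 is set in the ring closure: the C7 methyl cis to the C8 side chain is pseudo-axial and shields that face, so C5 enters anti to the side chain and C1 ends syn to it.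

Step 7
Reactants: 14 (3R,5S)-3-[2-[tert-butyl(dimethyl)silyl]oxyethyl]-4,4,8-trimethyl-2-oxaspiro[4.5]dec-7-en-1-one
Product: 17 (1S)-1-[(3R)-3,5-bis[[tert-butyl(dimethyl)silyl]oxy]-2-methylpentan-2-yl]-4-methylcyclohex-3-ene-1-carboxylic acid, via potassium hydroxy carboxylate 15 (not isolated), via silyl ester 16 (not isolated)
Conditions: KOH (1.5 equiv), MeOH/H2O, 60 °C, evaporate (toluene azeotrope); TBSOTf (3.5 equiv), 2,6-lutidine (5 equiv), CH2Cl2, −78 to 0 °C; then K2CO3, MeOH/THF/H2O, rt; AcOH to pH 5
Reagents that add atoms: potassium hydroxide, [K+].[OH-]; tert-butyldimethylsilyl trifluoromethanesulfonate, CC(C)(C)[Si](C)(C)OS(=O)(=O)C(F)(F)F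
Why: Saponification, exhaustive silylation and selective solvolysis of the silyl ester. The carboxyl is never protonated while the C8 hydroxyl is free, so the γ-hydroxy acid cannot close back to 14, and any primary silyl ether lost in the basic stage is restored; no stereocentre is involved.

Step 8
Reactants: 17 (1S)-1-[(3R)-3,5-bis[[tert-butyl(dimethyl)silyl]oxy]-2-methylpentan-2-yl]-4-methylcyclohex-3-ene-1-carboxylic acid
Product: 18 (1R,4S,6R)-6-bromo-4-[(3R)-3,5-bis[[tert-butyl(dimethyl)silyl]oxy]-2-methylpentan-2-yl]-1-methyl-2-oxabicyclo[2.2.2]octan-3-one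
Conditions: NBS (1.05 equiv), NaHCO3 (2 equiv), MeCN, 0 °C, dark
Reagents that add atoms: N-bromosuccinimide, O=C1CCC(=O)N1Br
Why: Bromolactonisation, the bromine counterpart of iodolactonisation; the closest known case is the conversion of 4-methylcyclohex-3-ene-1-carboxylic acids into 6-halo-1-methyl-2-oxabicyclo[2.2.2]octan-3-ones. NBS forms a bromonium ion reversibly on either face of C2=C3, but only the ion on the face away from the C6 carboxylate can be opened from within the molecule. The carboxylate oxygen attacks the tertiary C3 with ring B in a boat, a 6-exo closure that forms the C3–O bond and the bridged δ-lactone while bromine stays on C2. C3 is set by the tether: its oxygen must lie on the face that carries C11, and that face is fixed by C6. C2 is set by the anti course of the addition: bromine ends trans to the new C–O bond and therefore trans to C11. The step needs closure at C3 rather than at C2 (the five-membered mode, giving a 6-oxabicyclo[3.2.1]octan-7-one) or capture by water; the larger positive charge at the tertiary end of the unsymmetrical bromonium ion, the bulky C7 group that holds the carboxyl pseudo-axial over the ring, and the dry buffered medium secure this. The C8 oxygen is silylated, so it can neither attack the bromonium ion nor take the acyl group from the new lactone.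

Step 9
Reactants: 18 (1R,4S,6R)-6-bromo-4-[(3R)-3,5-bis[[tert-butyl(dimethyl)silyl]oxy]-2-methylpentan-2-yl]-1-methyl-2-oxabicyclo[2.2.2]octan-3-one
Product: 19 (1R,4S,6R)-6-bromo-4-[(3R)-3-[tert-butyl(dimethyl)silyl]oxy-5-hydroxy-2-methylpentan-2-yl]-1-methyl-2-oxabicyclo[2.2.2]octan-3-one
Conditions: HF·pyridine, pyridine, THF, 0 °C to rt
Reagents that add atoms: none
Why: Selective desilylation: the primary silyl ether is cleaved much faster than the neopentylic secondary one, and the lactone and the bromide are inert to buffered fluoride.

Step 10
Reactants: 19 (1R,4S,6R)-6-bromo-4-[(3R)-3-[tert-butyl(dimethyl)silyl]oxy-5-hydroxy-2-methylpentan-2-yl]-1-methyl-2-oxabicyclo[2.2.2]octan-3-one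
Product: 20 (1R,4S,6R)-6-bromo-4-[(3R)-3-[tert-butyl(dimethyl)silyl]oxy-5-iodo-2-methylpentan-2-yl]-1-methyl-2-oxabicyclo[2.2.2]octan-3-one
Conditions: I2 (1.3 equiv), PPh3 (1.3 equiv), imidazole (2.5 equiv), CH2Cl2, 0 °C to rt
Reagents that add atoms: iodine, II
Why: Appel-type iodination of a primary alcohol through its alkoxyphosphonium salt; no stereocentre is touched.

Step 11
Reactants: 20 (1R,4S,6R)-6-bromo-4-[(3R)-3-[tert-butyl(dimethyl)silyl]oxy-5-iodo-2-methylpentan-2-yl]-1-methyl-2-oxabicyclo[2.2.2]octan-3-one
Product: 23 (2R,3R,6S,8R)-2-bromo-8-[tert-butyl(dimethyl)silyl]oxy-3-hydroxy-3,7,7-trimethylspiro[5.5]undecan-11-one (target locants), via alkyllithium 21 (not isolated), via lithium hemiketalate 22 (not isolated)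
Conditions: t-BuLi (2.1 equiv), Et2O/pentane, −78 °C; AcOH, −78 °C, then warm
Reagents that add atoms: none
Why: Iodine–lithium exchange followed by intramolecular acylation of the primary alkyllithium by the lactone carbonyl (6-exo-trig), which forms C10–C11 and ring A. Exchange at the primary iodide is far faster than any reaction at the secondary bromide or the hindered carbonyl, and the tetrahedral alkoxide 22 is quenched cold. Its collapse on warming releases the C11 ketone and the C3 hydroxyl without touching a stereocentre.

Step 12
Reactants: 23 (2R,3R,6S,8R)-2-bromo-8-[tert-butyl(dimethyl)silyl]oxy-3-hydroxy-3,7,7-trimethylspiro[5.5]undecan-11-one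
Product: 24 (2R,3R,6S,8R)-2-bromo-3,8-dihydroxy-3,7,7-trimethylspiro[5.5]undecan-11-one (target locants)
Conditions: 48% aq. HF, MeCN, rt
Reagents that add atoms: none
Why: Acidic fluoride cleavage of the hindered secondary silyl ether, placed before the methylidene exists so that no acid-sensitive alkene is exposed; ketone, bromide and tertiary alcohol tolerate the conditions.

Step 13
Reactants: 24 (2R,3R,6S,8R)-2-bromo-3,8-dihydroxy-3,7,7-trimethylspiro[5.5]undecan-11-one
Product: 25 (2R,3R,6S,8S)-2,8-dibromo-3-hydroxy-3,7,7-trimethylspiro[5.5]undecan-11-one (target locants)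
Conditions: CBr4 (2.5 equiv), PPh3 (2.5 equiv), CH2Cl2, 0 °C to rt, no amine base
Reagents that add atoms: tetrabromomethane, BrC(Br)(Br)Br
Why: Appel bromination: the secondary hydroxyl becomes an alkoxyphosphonium leaving group that bromide displaces from the rear, turning the (8R) oxygen into the (8S) bromide by inversion. The tertiary C3 hydroxyl is too hindered to be activated, and the absence of base limits elimination.

Step 14
Reactants: 25 (2R,3R,6S,8S)-2,8-dibromo-3-hydroxy-3,7,7-trimethylspiro[5.5]undecan-11-one
Product: 26 (2R,3R,6R,8S)-2,8-dibromo-3,7,7-trimethyl-11-methylidenespiro[5.5]undecan-3-ol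
Conditions: Zn, CH2Br2, TiCl4, THF (reagent preformed at −40 to 5 °C); 25, CH2Cl2, 0 °C to rt
Reagents that add atoms: dibromomethane, BrCBr
Why: Lombardo–Takai methylenation: a non-basic titanium methylidene equivalent converts the hindered C11 ketone into the exocyclic alkene without enolisation, so the bromohydrin is not pushed towards the epoxide and the alkyl bromides are left alone. No stereocentre is affected.

## Compound list

1 | 3-[tert-butyl(dimethyl)silyl]oxypropan-1-ol | OCCCO[Si](C)(C)C(C)(C)C | starting material
2 | 3-methylbuta-1,2-diene | C=C=C(C)C | starting material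
3 | 3-[tert-butyl(dimethyl)silyl]oxypropanal | O=CCCO[Si](C)(C)C(C)(C)C | intermediate
4 | (3R)-1-[tert-butyl(dimethyl)silyl]oxy-4,4-dimethylhex-5-en-3-ol | C=CC(C)(C)[C@H](O)CCO[Si](C)(C)C(C)(C)C | intermediate
5 | 9-[(4R)-6-[tert-butyl(dimethyl)silyl]oxy-4-hydroxy-3,3-dimethylhexyl]-9-borabicyclo[3.3.1]nonane (hydroxyl drawn free; it may be held as its borinate) | CC(C)(C)[Si](C)(C)OCC[C@@H](O)C(C)(C)CCB1C2CCCC1CCC2 | intermediate
6 | (4R)-6-[tert-butyl(dimethyl)silyl]oxy-3,3-dimethylhexane-1,4-diol | OCCC(C)(C)[C@H](O)CCO[Si](C)(C)C(C)(C)C | intermediate
7 | (5R)-5-[2-[tert-butyl(dimethyl)silyl]oxyethyl]-4,4-dimethyloxolan-2-ol (both anomers) | OC1CC(C)(C)[C@@H](CCO[Si](C)(C)C(C)(C)C)O1 | intermediate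
8 | (5R)-5-[2-[tert-butyl(dimethyl)silyl]oxyethyl]-4,4-dimethyloxolan-2-one | CC(C)(C)[Si](C)(C)OCC[C@H]1OC(=O)CC1(C)C | intermediate
9 | 4-methyl-5,6-dihydro-2H-pyran-2-one | CC1=CC(=O)OCC1 | starting material
10 | (2Z)-3-methylpent-2-ene-1,5-diol | OCC/C(C)=C\CO | intermediate
11 | (2Z)-3-methylpent-2-ene-1,5-diyl dimethanesulfonate | CS(=O)(=O)OCC/C(C)=C\COS(C)(=O)=O | intermediate
12 | (2Z)-1,5-dibromo-3-methylpent-2-ene | BrCC/C(C)=C\CBr | intermediate
13 | (5R)-3-[(2Z)-5-bromo-3-methylpent-2-enyl]-5-[2-[tert-butyl(dimethyl)silyl]oxyethyl]-4,4-dimethyloxolan-2-one (C3 epimers) | CC(C)(C)[Si](C)(C)OCC[C@H]1OC(=O)C(C/C=C(C)\CCBr)C1(C)C | intermediate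
14 | (3R,5S)-3-[2-[tert-butyl(dimethyl)silyl]oxyethyl]-4,4,8-trimethyl-2-oxaspiro[4.5]dec-7-en-1-one | CC(C)(C)[Si](C)(C)OCC[C@H]1OC(=O)[C@]2(CCC(C)=CC2)C1(C)C | intermediate
15 | potassium (1S)-1-[(3R)-5-[tert-butyl(dimethyl)silyl]oxy-3-hydroxy-2-methylpentan-2-yl]-4-methylcyclohex-3-ene-1-carboxylate | CC(C)(C)[Si](C)(C)OCC[C@@H](O)C(C)(C)[C@]1(C(=O)[O-])CCC(C)=CC1.[K+] | intermediate
16 | tert-butyl(dimethyl)silyl (1S)-1-[(3R)-3,5-bis[[tert-butyl(dimethyl)silyl]oxy]-2-methylpentan-2-yl]-4-methylcyclohex-3-ene-1-carboxylate | CC(C)(C)[Si](C)(C)OCC[C@@H](O[Si](C)(C)C(C)(C)C)C(C)(C)[C@]1(C(=O)O[Si](C)(C)C(C)(C)C)CCC(C)=CC1 | intermediate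
17 | (1S)-1-[(3R)-3,5-bis[[tert-butyl(dimethyl)silyl]oxy]-2-methylpentan-2-yl]-4-methylcyclohex-3-ene-1-carboxylic acid | CC(C)(C)[Si](C)(C)OCC[C@@H](O[Si](C)(C)C(C)(C)C)C(C)(C)[C@]1(C(=O)O)CCC(C)=CC1 | intermediate
18 | (1R,4S,6R)-6-bromo-4-[(3R)-3,5-bis[[tert-butyl(dimethyl)silyl]oxy]-2-methylpentan-2-yl]-1-methyl-2-oxabicyclo[2.2.2]octan-3-one | CC(C)(C)[Si](C)(C)OCC[C@@H](O[Si](C)(C)C(C)(C)C)C(C)(C)[C@@]12CC[C@@](C)(OC1=O)[C@H](Br)C2 | intermediate
19 | (1R,4S,6R)-6-bromo-4-[(3R)-3-[tert-butyl(dimethyl)silyl]oxy-5-hydroxy-2-methylpentan-2-yl]-1-methyl-2-oxabicyclo[2.2.2]octan-3-one | OCC[C@@H](O[Si](C)(C)C(C)(C)C)C(C)(C)[C@@]12CC[C@@](C)(OC1=O)[C@H](Br)C2 | intermediate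
20 | (1R,4S,6R)-6-bromo-4-[(3R)-3-[tert-butyl(dimethyl)silyl]oxy-5-iodo-2-methylpentan-2-yl]-1-methyl-2-oxabicyclo[2.2.2]octan-3-one | ICC[C@@H](O[Si](C)(C)C(C)(C)C)C(C)(C)[C@@]12CC[C@@](C)(OC1=O)[C@H](Br)C2 | intermediate
21 | [(3R)-4-[(1R,4S,6R)-6-bromo-1-methyl-3-oxo-2-oxabicyclo[2.2.2]octan-4-yl]-3-[tert-butyl(dimethyl)silyl]oxy-4-methylpentyl]lithium | [Li]CC[C@@H](O[Si](C)(C)C(C)(C)C)C(C)(C)[C@@]12CC[C@@](C)(OC1=O)[C@H](Br)C2 | intermediate
22 | lithium hemiketalate formed by attack of C10 on C11 (tricyclic alkoxide; hemiketal carbon unassigned, it is lost on collapse) | [Li+].[O-]C12CC[C@@H](O[Si](C)(C)C(C)(C)C)C(C)(C)[C@@]13CC[C@@](C)(O2)[C@H](Br)C3 | intermediate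
23 | (2R,3R,6S,8R)-2-bromo-8-[tert-butyl(dimethyl)silyl]oxy-3-hydroxy-3,7,7-trimethylspiro[5.5]undecan-11-one (target locants) | O=C1CC[C@@H](O[Si](C)(C)C(C)(C)C)C(C)(C)[C@@]12CC[C@@](C)(O)[C@H](Br)C2 | intermediate
24 | (2R,3R,6S,8R)-2-bromo-3,8-dihydroxy-3,7,7-trimethylspiro[5.5]undecan-11-one (target locants) | O=C1CC[C@@H](O)C(C)(C)[C@@]12CC[C@@](C)(O)[C@H](Br)C2 | intermediate
25 | (2R,3R,6S,8S)-2,8-dibromo-3-hydroxy-3,7,7-trimethylspiro[5.5]undecan-11-one (target locants) | O=C1CC[C@H](Br)C(C)(C)[C@@]12CC[C@@](C)(O)[C@H](Br)C2 | intermediate
26 | (2R,3R,6R,8S)-2,8-dibromo-3,7,7-trimethyl-11-methylidenespiro[5.5]undecan-3-ol | C=C1CC[C@H](Br)C(C)(C)[C@@]12CC[C@@](C)(O)[C@H](Br)C2 | target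

## Step count and least certain steps

Total: 14 steps. Longest linear sequence: 12 steps (steps 1–3 and 6–14); steps 4 and 5 are the side branch.

**Step 8 (key step).** The most likely failure is closure of the carboxylate on the secondary C2 in the five-membered mode, which is kinetically easy for cyclohex-3-ene carboxylates, or interception of the bromonium ion by traces of water. Closure at C3 also has to pass through a boat carrying a very bulky C6 substituent. The fallback sets out from 17 and uses mercurilactonisation with Hg(OCOCF3)2 and NaHCO3 in MeCN, followed by exchange with KBr, to give the bromomercurio lactone F1. Oxymercuration is reversible and strongly Markovnikov, so the oxygen should settle on C3 under thermodynamic control, with mercury trans on C2. Treatment of F1 with Br2 and LiBr in pyridine under oxygen replaces mercury by bromine with retention, and the route is rejoined at 18.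

**Step 13.** Backside attack at a neopentylic ring carbon is slow, so β-elimination towards C9 and migration of a C7 methyl group can outrun substitution. The fallback sets out from 24 and separates activation from displacement: ClCH2SO2Cl in pyridine at 0 °C gives the chloromethanesulfonate F2, selectively at the secondary hydroxyl, and LiBr in DMF (or Bu4NBr in toluene) then displaces it with inversion. The route is rejoined at 25.

**Step 6.** The amide base or the enolate may dehydrobrominate the homoallylic bromide arm, whose β-hydrogens are allylic, and facial control in the ring closure rests on a bias transmitted through C7. The fallback sets out from 8 and forms the two bonds separately. LiN(iPr)2 and allyl bromide give the allyl lactone F3. A second enolisation and alkylation with 3-methylbut-3-en-1-yl trifluoromethanesulfonate at −78 °C, again anti to the C8 side chain, gives the diene lactone F4. Ring-closing metathesis with the second-generation Grubbs catalyst in CH2Cl2 then closes ring B, and the route is rejoined at 14.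

**Step 7.** While the carboxyl is transiently a silyl ester, the free C8 hydroxyl may re-lactonise faster than it is silylated. The fallback sets out from 14 and changes the order of events: after saponification the solution of carboxylate 15 is buffered to pH 8–9 with NaHCO3 and treated directly with NBS in THF/H2O at 0 °C. This gives the hydroxy bromolactone F5, which is silylated at once with TBSOTf and 2,6-lutidine at −78 °C. The route is rejoined at 18.

**Step 11.** Exchange or elimination at the secondary C2 bromide, migration of silicon from the C8 oxygen to the C10 carbanion, early collapse of the tetrahedral intermediate followed by a second addition, or epoxide closure of the freed alkoxide may all compete. The fallback sets out from 20 and replaces the organolithium by a stabilised carbanion. PhSO2Na in DMF gives the sulfone F6. LiN(iPr)2 (2.2 equiv) in THF at −78 °C closes ring A by acylation of the sulfonyl carbanion to give the β-keto sulfone F7. SmI2 in THF/MeOH at −78 °C removes the sulfonyl group, and the route is rejoined at 23.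

**Step 14.** The titanium methylidene may add too slowly to a carbonyl flanked by the spiro carbon, giving incomplete conversion. The fallback sets out from 25 and uses a two-stage Peterson olefination: Me3SiCH2Li with CeCl3 in THF at −78 °C adds to the ketone to give the β-hydroxysilane F8, and aq. HF in MeCN at 0 °C brings about the elimination. The route is rejoined at 26.

## Further compounds

F1 | step 8 | (1R,4S,6R)-6-(bromomercurio)-4-[(3R)-3,5-bis[[tert-butyl(dimethyl)silyl]oxy]-2-methylpentan-2-yl]-1-methyl-2-oxabicyclo[2.2.2]octan-3-one | CC(C)(C)[Si](C)(C)OCC[C@@H](O[Si](C)(C)C(C)(C)C)C(C)(C)[C@@]12CC[C@@](C)(OC1=O)[C@H]([Hg]Br)C2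
F2 | step 13 | (2R,3R,6S,8R)-2-bromo-3-hydroxy-3,7,7-trimethyl-11-oxospiro[5.5]undecan-8-yl chloromethanesulfonate (target locants) | O=C1CC[C@@H](OS(=O)(=O)CCl)C(C)(C)[C@@]12CC[C@@](C)(O)[C@H](Br)C2
F3 | step 6 | (5R)-5-[2-[tert-butyl(dimethyl)silyl]oxyethyl]-4,4-dimethyl-3-(prop-2-enyl)oxolan-2-one (C3 epimers) | CC(C)(C)[Si](C)(C)OCC[C@H]1OC(=O)C(CC=C)C1(C)C
F4 | step 6 | (3S,5R)-5-[2-[tert-butyl(dimethyl)silyl]oxyethyl]-4,4-dimethyl-3-(3-methylbut-3-enyl)-3-(prop-2-enyl)oxolan-2-one | CC(C)(C)[Si](C)(C)OCC[C@H]1OC(=O)[C@](CC=C)(CCC(C)=C)C1(C)C
F5 | step 7 | (1R,4S,6R)-6-bromo-4-[(3R)-5-[tert-butyl(dimethyl)silyl]oxy-3-hydroxy-2-methylpentan-2-yl]-1-methyl-2-oxabicyclo[2.2.2]octan-3-one | CC(C)(C)[Si](C)(C)OCC[C@@H](O)C(C)(C)[C@@]12CC[C@@](C)(OC1=O)[C@H](Br)C2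
F6 | step 11 | (1R,4S,6R)-4-[(3R)-5-(benzenesulfonyl)-3-[tert-butyl(dimethyl)silyl]oxy-2-methylpentan-2-yl]-6-bromo-1-methyl-2-oxabicyclo[2.2.2]octan-3-one | O=S(=O)(CC[C@@H](O[Si](C)(C)C(C)(C)C)C(C)(C)[C@@]12CC[C@@](C)(OC1=O)[C@H](Br)C2)c1ccccc1
F7 | step 11 | (2R,3R,6S,8R)-10-(benzenesulfonyl)-2-bromo-8-[tert-butyl(dimethyl)silyl]oxy-3-hydroxy-3,7,7-trimethylspiro[5.5]undecan-11-one (target locants; C10 epimers) | O=C1C(S(=O)(=O)c3ccccc3)C[C@@H](O[Si](C)(C)C(C)(C)C)C(C)(C)[C@@]12CC[C@@](C)(O)[C@H](Br)C2
F8 | step 14 | (2R,3R,6S,8S)-2,8-dibromo-3,7,7-trimethyl-11-(trimethylsilylmethyl)spiro[5.5]undecane-3,11-diol (target locants; C11 unassigned) | C[Si](C)(C)CC1(O)CC[C@H](Br)C(C)(C)[C@@]12CC[C@@](C)(O)[C@H](Br)C2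
A1 | alternative 1 | 4-[(3S)-3-bromo-2-methylhept-6-yn-2-yl]phenol | C#CCC[C@H](Br)C(C)(C)c1ccc(O)cc1
A2 | alternative 1 | (8S)-8-bromo-7,7-dimethyl-11-methylidenespiro[5.5]undeca-1,4-dien-3-one | C=C1CC[C@H](Br)C(C)(C)C12C=CC(=O)C=C2
A3 | alternative 2 | 5-[(5R)-5-[tert-butyl(dimethyl)silyl]oxy-2,6,6-trimethylcyclohex-1-en-1-yl]-1-diazopentan-2-one | [N-]=[N+]=CC(=O)CCCC1=C(C)CC[C@@H](O[Si](C)(C)C(C)(C)C)C1(C)C
A4 | alternative 2 | tricyclic cyclopropyl ketone (cyclopropane C1–C6–C11, ketone at C2, C8 tert-butyldimethylsilyl ether) | O=C1CCC[C@@]23[C@@H]1[C@]2(C)CC[C@@H](O[Si](C)(C)C(C)(C)C)C3(C)C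
A5 | alternative 2 | (6R,8R)-8-[tert-butyl(dimethyl)silyl]oxy-7,7-dimethyl-11-methylidenespiro[5.5]undecan-2-one (target locants) | C=C1CC[C@@H](O[Si](C)(C)C(C)(C)C)C(C)(C)[C@@]12CCCC(=O)C2
A6 | alternative 3 | (4R)-4-[tert-butyl(dimethyl)silyl]oxy-5,5-dimethylcyclohex-2-en-1-one | O=C1C=C[C@@H](O[Si](C)(C)C(C)(C)C)C(C)(C)C1
A7 | alternative 3 | (4R,5R)-5-(2-iodoethyl)-4-(iodomethyl)-2,2,5-trimethyl-1,3-dioxolane | ICC[C@@]1(C)OC(C)(C)O[C@H]1CI
A8 | alternative 3 | spiro enone with C8 tert-butyldimethylsilyl ether and C2/C3 acetonide | O=C1C=C[C@@H](O[Si](C)(C)C(C)(C)C)C(C)(C)[C@@]12CC[C@@]3(C)OC(C)(C)O[C@H]3C2
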